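## Plan

1. Cuts: the lactone C3–CH2(ring A) bond; O1–C2 and C2–C3 of the ring B dihydrobenzofuran in one operation; C7'–C8' of the ring A diol side chain; the lactone back to an arylidene succinate.
2. Enabling feature: in the dihydrobenzofuran, O1 is attached to C7a and C3 to the neighbouring C3a, and C2 bears only H and the guaiacyl ring. O1–C7a–C3a–C3 is therefore an o-quinone methide (methide carbon = C3) and C2 is a one-carbon benzylic sulfonium ylide.
3. Forward order: butyrolactone ring (Stobbe, hydrogenation, reduction–lactonisation), side-chain build-up on ring B, dihydrofuran ring by (4+1) annulation, attachment of the ring A fragment at lactone C3, global desilylation.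
4. Stereochemistry: lactone C4 (S) comes from Rh/Et-DuPhos hydrogenation and lactone C3 (S) from alkylation anti to the C4 substituent. Dihydrobenzofuran C2 (R) comes from a C2-symmetric (2R,5R)-2,5-dimethylthiolane in the ylide and its C3 (S) from the trans-selective closure. C7' (S) and C8' (S) come from an Evans-type magnesium-catalysed anti-aldol.

Key step: step 16

Locants and abbreviations: C7' is the side-chain carbinol carbon, C8' the carbon bearing ring A, and C9' the CH2OH carbon. TBS = tert-butyldimethylsilyl, TIPS = triisopropylsilyl.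

Assumption: the absolute sense of the three reagent-controlled steps (3, 16, 21) is carried over from itaconate half-esters, from aldehyde epoxidation with the same thiolanium ylide type, and from chelate-controlled imide enolate reactions. If one proved reversed on these substrates, the mirror-image ligand, sulfide or auxiliary would be used with no other change.

## Route

Step 1
Reactants: 1 5-bromovanillin
Product: 2 4-(benzyloxy)-3-bromo-5-methoxybenzaldehyde
Conditions: BnBr, K2CO3, DMF, 50 °C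
Reagents that add atoms: benzyl bromide, BrCc1ccccc1
Why: Williamson etherification of the acidic phenol; the benzyl ether survives alkoxide, borohydride, palladium coupling and osmylation and leaves later by hydrogenolysis.

Step 2
Reactants: 2 4-(benzyloxy)-3-bromo-5-methoxybenzaldehyde; 3 dimethyl succinate
Product: 4 (E)-4-[4-(benzyloxy)-3-bromo-5-methoxyphenyl]-3-(methoxycarbonyl)but-3-enoic acid
Conditions: NaOMe, MeOH, reflux; then aq. HCl
Reagents that add atoms: none
Why: Stobbe condensation, in which the succinate enolate adds to the aldehyde, the alkoxide lactonises onto the distal ester and E1cB opening of that lactone gives the (E)-arylidene half-ester, as is routine for O-benzylvanillins.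

Step 3
Reactants: 4 (E)-arylidene half-ester
Product: 5 (3S)-4-[4-(benzyloxy)-3-bromo-5-methoxyphenyl]-3-(methoxycarbonyl)butanoic acid
Conditions: [Rh(cod)((R,R)-Et-DuPhos)]BF4 (0.5 mol %), H2 (6 bar), MeOH, rt
Reagents that add atoms: none
Why: Rhodium-catalysed asymmetric hydrogenation of a Stobbe-derived itaconate half-ester, in which the carboxyl group binds the cationic rhodium centre and the bisphospholane opens one alkene face to H2, setting the S centre (later lactone C4), while aryl bromide and benzyl ether are inert to this catalyst.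

Step 4
Reactants: 5 (3S)-half-ester
Product: 7 (4S)-4-[4-(benzyloxy)-3-bromo-5-methoxybenzyl]oxolan-2-one, via hydroxy acid 6 (not isolated)
Conditions: KOH (1 equiv), EtOH; CaCl2, NaBH4, EtOH, −10 °C to rt; then 2 M HCl, rt
Reagents that add atoms: none
Why: Chemoselective ester reduction by Ca(BH4)2 made in situ (the carboxylate salt is inert) followed by acid-catalysed lactonisation, the classical entry to β-benzyl-γ-butyrolactones, with the stereocentre not involved.

Step 5
Reactants: 7 bromolactone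
Product: 8 (4S)-4-[4-(benzyloxy)-3-ethenyl-5-methoxybenzyl]oxolan-2-one
Conditions: CH2=CHBpin, PdCl2(dppf) (3 mol %), K2CO3, dioxane/H2O, 80 °C; dilute HCl work-up
Reagents that add atoms: vinylboronic acid pinacol ester, C=CB1OC(C)(C)C(C)(C)O1
Why: Suzuki–Miyaura vinylation of the aryl bromide; any lactone opened by carbonate recloses on the acidic work-up.

Step 6
Reactants: 8 vinyl lactone
Product: 9 (4S)-4-[4-(benzyloxy)-3-(1,2-dihydroxyethyl)-5-methoxybenzyl]oxolan-2-one (both carbinol epimers)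
Conditions: K2OsO4·2H2O (1 mol %), NMO, acetone/H2O, rt
Reagents that add atoms: N-methylmorpholine N-oxide, C[N+]1([O-])CCOCC1; water, O
Why: Upjohn dihydroxylation of the styrene; the new carbinol centre is left uncontrolled because it becomes planar in 21.

Step 7
Reactants: 9 diol
Product: 10 (4S)-4-{4-(benzyloxy)-3-[2-(TBS-oxy)-1-hydroxyethyl]-5-methoxybenzyl}oxolan-2-one
Conditions: TBSCl (1.05 equiv), imidazole, CH2Cl2, 0 °C
Reagents that add atoms: tert-butyldimethylsilyl chloride, CC(C)(C)[Si](C)(C)Cl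
Why: Sterically controlled monosilylation of the primary hydroxyl of a 1,2-diol.

Step 8
Reactants: 10 benzyl ether
Product: 11 (4S)-4-{4-hydroxy-3-[2-(TBS-oxy)-1-hydroxyethyl]-5-methoxybenzyl}oxolan-2-one
Conditions: H2 (1 atm), Pd/C, EtOAc, rt
Reagents that add atoms: none
Why: Neutral hydrogenolysis of the aryl benzyl ether, much faster than that of the unactivated secondary benzylic alcohol, frees the phenol needed for quinone methide formation.

Step 9
Reactants: 11 o-hydroxybenzyl alcohol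
Product: 12 (4S)-4-{4-hydroxy-3-[2-(TBS-oxy)-1-(p-tolylsulfonyl)ethyl]-5-methoxybenzyl}oxolan-2-one (either sulfone epimer)
Conditions: p-TolSO2H (1.5 equiv), 4 Å MS, CH2Cl2, rt
Reagents that add atoms: p-toluenesulfinic acid, Cc1ccc(S(=O)O)cc1
Why: Dehydrative sulfinate substitution of an o-hydroxybenzyl alcohol, the standard preparation of 2-(1-tosylalkyl)phenols, in which the ortho phenol assists loss of water and the sulfinate sulfur captures the benzylic carbon; the sulfone epimers are equivalent for step 16.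

Step 10
Reactants: 13 (2S,5S)-hexane-2,5-diol
Product: 14 (2S,5S)-hexane-2,5-diyl dimethanesulfonate
Conditions: MsCl, Et3N, CH2Cl2, 0 °C
Reagents that add atoms: methanesulfonyl chloride, CS(=O)(=O)Cl
Why: Mesylation of both secondary alcohols with retention at carbon.

Step 11
Reactants: 14 dimesylate
Product: 15 (2R,5R)-2,5-dimethylthiolane
Conditions: Na2S·9H2O, EtOH, rt to 40 °C
Reagents that add atoms: sodium sulfide, [Na+].[Na+].[S-2]
Why: Double SN2 displacement by sulfide, each with inversion, converts the (S,S)-dimesylate into the C2-symmetric (R,R)-thiolane.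

Step 12
Reactants: 16 vanillin
Product: 17 3-methoxy-4-(TIPS-oxy)benzaldehyde
Conditions: TIPSCl, imidazole, DMF, rt
Reagents that add atoms: triisopropylsilyl chloride, CC(C)[Si](Cl)(C(C)C)C(C)C
Why: Phenol silylation; the bulky TIPS group is chosen because its aryl ether resists carbonate and phenoxide in step 16, and 17 serves both the ylide branch and the aldol of step 21.

Step 13
Reactants: 17 TIPS-vanillin
Product: 18 [3-methoxy-4-(TIPS-oxy)phenyl]methanol
Conditions: NaBH4, MeOH, 0 °C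
Reagents that add atoms: none
Why: Borohydride reduction of an aromatic aldehyde.

Step 14
Reactants: 18 benzylic alcohol
Product: 19 4-(bromomethyl)-2-methoxy-1-(TIPS-oxy)benzene
Conditions: PBr3, Et2O, 0 °C
Reagents that add atoms: phosphorus tribromide, BrP(Br)Br
Why: Bromination of an electron-rich benzylic alcohol with PBr3, the usual preparation of 4-silyloxy-3-methoxybenzyl bromides.

Step 15
Reactants: 19 benzylic bromide; 15 (2R,5R)-2,5-dimethylthiolane
Product: 20 (2R,5R)-1-[3-methoxy-4-(TIPS-oxy)benzyl]-2,5-dimethylthiolan-1-ium triflate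
Conditions: 15 (1.2 equiv), AgOTf, CH2Cl2, −20 °C to rt, dark
Reagents that add atoms: silver triflate, [Ag+].[O-]S(=O)(=O)C(F)(F)F
Why: S-Alkylation of the sulfide driven by precipitation of AgBr; the homotopic lone pairs of the C2-symmetric sulfide give one sulfonium salt, and the triflate counter-ion cannot reverse the alkylation.

Step 16
Reactants: 12 tosyl phenol lactone; 20 thiolanium triflate
Product: 24 (4S)-4-({(2R,3S)-3-[(TBS-oxy)methyl]-7-methoxy-2-[3-methoxy-4-(TIPS-oxy)phenyl]-2,3-dihydro-1-benzofuran-5-yl}methyl)oxolan-2-one, via o-quinone methide 21 (not isolated), via benzylic ylide 22 (not isolated), via betaine 23 (not isolated)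
Conditions: 20 (2 equiv), Cs2CO3 (4 equiv), MeCN, −20 to 0 °C, 12 added slowly
Reagents that add atoms: none
Why: Proposed new method: Cs2CO3 deprotonates the phenol of 12, which expels p-toluenesulfinate (E1cB) to give o-quinone methide 21, and reversibly deprotonates 20 to the semi-stabilised benzylic ylide 22; the ylide carbon bonds to the methide carbon with rearomatisation (C2–C3) to give betaine 23, whose phenoxide displaces the thiolane at C2 with inversion (O1–C2), a 5-exo-tet closure of the dihydrofuran ring. The closest known reaction type is the carbonate-mediated (4+1) annulation of o-quinone methides released from 2-(1-tosylalkyl)phenols with carbonyl-stabilised sulfonium ylides, which gives trans-2,3-dihydrobenzofurans, together with carbonate-mediated aziridination and epoxidation by benzylic sulfonium salts of chiral sulfides; the benzylic ylide, the chiral thiolane and the CH2OSi-substituted methide are the extension. C2 is controlled by the C2-symmetric thiolane: with the aryl group turned away from the ring, the methyl group cis to the ylide carbon shields one face, so bonding occurs on the face that gives (S,S)-epoxides with aromatic aldehydes and, after SN2 inversion, 2R here. C3 is controlled relative to C2: the approach that keeps the guaiacyl ring and the CH2OTBS group apart leads to the betaine that can align phenoxide and sulfonium anti-periplanar without eclipsing them, so the trans (2R,3S) ring should close fastest. The step needs ylide capture to outrun the 1,5-hydrogen shift of 21 to a vinyl phenol and O-benzylation of the phenoxide by 20, which is served by slow addition of 12 to excess 20, by reversible re-addition of sulfinate that keeps 21 dilute, and by the fast loss of sulfinate from the ortho phenoxide. The lactone centre is too remote to steer the annulation but turns any (2S,3R) product into a separable diastereomer, and lactone and silyl ethers tolerate suspended carbonate at low temperature.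

Step 17
Reactants: 25 methyl 3-bromo-4-hydroxy-5-methoxybenzoate
Product: 26 methyl 3-bromo-4-(TBS-oxy)-5-methoxybenzoate
Conditions: TBSCl, imidazole, DMF, rt
Reagents that add atoms: tert-butyldimethylsilyl chloride, CC(C)(C)[Si](C)(C)Cl
Why: Phenol silylation; the doubly ortho-flanked aryl TBS ether is robust through the rest of the ring A sequence.

Step 18
Reactants: 26 aryl bromide
Product: 27 methyl 3-(2-tert-butoxy-2-oxoethyl)-4-(TBS-oxy)-5-methoxybenzoate
Conditions: ClZnCH2CO2t-Bu, Pd(dba)2 (2 mol %), P(t-Bu)3 (2 mol %), THF, rt to 50 °C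
Reagents that add atoms: (2-tert-butoxy-2-oxoethyl)zinc chloride, CC(C)(C)OC(=O)C[Zn]Cl
Why: Palladium-catalysed α-arylation of a Reformatsky-type zinc enolate (Negishi-type coupling), neutral enough for the methyl ester and the aryl silyl ether.

Step 19
Reactants: 27 tert-butyl ester
Product: 28 [2-(TBS-oxy)-3-methoxy-5-(methoxycarbonyl)phenyl]acetic acid
Conditions: TFA, CH2Cl2, 0 °C to rt
Reagents that add atoms: none
Why: Acidolysis of the tert-butyl ester by loss of isobutene, which leaves the methyl ester and the hindered aryl TBS ether in place.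

Step 20
Reactants: 28 arylacetic acid; 29 (4S)-4-benzyl-1,3-oxazolidin-2-one
Product: 31 methyl 3-{2-[(4S)-4-benzyl-2-oxo-1,3-oxazolidin-3-yl]-2-oxoethyl}-4-(TBS-oxy)-5-methoxybenzoate, via mixed pivalic anhydride 30 (not isolated)
Conditions: PivCl, Et3N, THF, −20 °C; then 29, LiCl, rt
Reagents that add atoms: pivaloyl chloride, CC(C)(C)C(=O)Cl (atoms carried only by intermediate 30)
Why: N-Acylation of the Evans oxazolidinone through the mixed pivalic anhydride under LiCl/Et3N conditions.

Step 21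
Reactants: 31 arylacetyl imide; 17 TIPS-vanillin
Product: 33 (2R,3S)-anti-aldol imide methyl 3-{(2R,3S)-1-[(4S)-4-benzyl-2-oxo-1,3-oxazolidin-3-yl]-3-hydroxy-3-[3-methoxy-4-(TIPS-oxy)phenyl]-1-oxopropan-2-yl}-4-(TBS-oxy)-5-methoxybenzoate, via trimethylsilyl ether 32 (not isolated)
Conditions: MgCl2 (0.2 equiv), Et3N, TMSCl, EtOAc, rt; then TFA (cat.), MeOH
Reagents that add atoms: chlorotrimethylsilane, C[Si](C)(C)Cl (atoms carried only by intermediate 32)
Why: Magnesium halide-catalysed Evans anti-aldol (soft enolisation with silyl trapping) with a non-enolisable aromatic aldehyde, in which the chelated (Z)-magnesium enolate reacts on the face away from the benzyl group (C8', 2R in the imide), the boat-like transition state gives the anti carbinol (C7', 3S), and TMSCl traps the aldolate before retro-aldol.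

Step 22
Reactants: 33 aldol imide
Product: 34 methyl 4-(TBS-oxy)-3-{(1S,2S)-1,3-dihydroxy-1-[3-methoxy-4-(TIPS-oxy)phenyl]propan-2-yl}-5-methoxybenzoate
Conditions: LiBH4, MeOH (1 equiv), THF, 0 °C
Reagents that add atoms: none
Why: Reductive removal of the auxiliary with LiBH4, the imide carbonyl being far more electrophilic than the electron-rich methyl benzoate; no stereocentre is touched (C8' changes descriptor from R to S only through ligand ranking).

Step 23
Reactants: 34 diol
Product: 35 methyl 4-(TBS-oxy)-3-{(1S,2S)-1,3-bis(TBS-oxy)-1-[3-methoxy-4-(TIPS-oxy)phenyl]propan-2-yl}-5-methoxybenzoate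
Conditions: TBSOTf (excess), 2,6-lutidine, CH2Cl2, 0 °C
Reagents that add atoms: tert-butyldimethylsilyl triflate, CC(C)(C)[Si](C)(C)OS(=O)(=O)C(F)(F)F
Why: Silylation of both hydroxyls with TBSOTf; because the ring A phenol also carries TBS, any aryl-to-alkyl silyl migration in step 22 is made good here by the excess reagent.

Step 24
Reactants: 35 methyl benzoate
Product: 36 the corresponding benzylic alcohol, [4-(TBS-oxy)-3-{(1S,2S)-1,3-bis(TBS-oxy)-1-[3-methoxy-4-(TIPS-oxy)phenyl]propan-2-yl}-5-methoxyphenyl]methanol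
Conditions: i-Bu2AlH (2.5 equiv), CH2Cl2, −78 °C; aq. potassium sodium tartrate
Reagents that add atoms: none
Why: i-Bu2AlH reduction of the benzoate to the benzylic alcohol, with silyl ethers inert.

Step 25
Reactants: 36 benzylic alcohol
Product: 37 the corresponding benzylic bromide (ring A fragment)
Conditions: CBr4, PPh3, CH2Cl2, 0 °C
Reagents that add atoms: carbon tetrabromide, BrC(Br)(Br)Br
Why: Appel bromination under neutral conditions that spare all silyl ethers; the bromide is used without storage.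

Step 26
Reactants: 24 dihydrobenzofuran lactone; 37 ring A benzylic bromide
Product: 39 hexasilylated (3S,4S)-trans-dibenzylbutyrolactone, via lithium enolate 38 (not isolated)
Conditions: LiN(SiMe3)2, THF, −78 °C; then 37, DMPU, −78 to −30 °C
Reagents that add atoms: lithium hexamethyldisilazide, [Li+].C[Si](C)(C)[N-][Si](C)(C)C (lithium carried only by intermediate 38)
Why: Alkylation of a β-substituted γ-butyrolactone lithium enolate, the standard dibenzylbutyrolactone lignan construction, in which the bromide approaches anti to the C4 substituent and sets lactone C3 as S (trans).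

Step 27
Reactants: 39 hexasilyl ether
Product: 40 target CNP0186558.3
Conditions: Bu4NF, AcOH (1:1, excess), THF, 0 °C to rt
Reagents that add atoms: none
Why: Fluoride-mediated global desilylation of four TBS and two TIPS ethers; acetic acid keeps the liberated phenols protonated, so that neither the C7' carbinol nor the C2–O1 bond ionises through a p-quinone methide and the lactone stays closed.

## Compound list

1 | 5-bromovanillin | COc1cc(C=O)cc(Br)c1O | starting material
2 | 4-(benzyloxy)-3-bromo-5-methoxybenzaldehyde | COc1cc(C=O)cc(Br)c1OCc1ccccc1 | intermediate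
3 | dimethyl succinate | COC(=O)CCC(=O)OC | starting material
4 | (E)-4-[4-(benzyloxy)-3-bromo-5-methoxyphenyl]-3-(methoxycarbonyl)but-3-enoic acid | COC(=O)/C(CC(=O)O)=C/c1cc(Br)c(OCc2ccccc2)c(OC)c1 | intermediate
5 | (3S)-4-[4-(benzyloxy)-3-bromo-5-methoxyphenyl]-3-(methoxycarbonyl)butanoic acid | COC(=O)[C@H](CC(=O)O)Cc1cc(Br)c(OCc2ccccc2)c(OC)c1 | intermediate
6 | (3S)-4-[4-(benzyloxy)-3-bromo-5-methoxyphenyl]-3-(hydroxymethyl)butanoic acid | O=C(O)C[C@H](Cc1cc(Br)c(OCc2ccccc2)c(OC)c1)CO | intermediate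
7 | (4S)-4-[4-(benzyloxy)-3-bromo-5-methoxybenzyl]oxolan-2-one | O=C1C[C@H](Cc2cc(Br)c(OCc3ccccc3)c(OC)c2)CO1 | intermediate
8 | (4S)-4-[4-(benzyloxy)-3-ethenyl-5-methoxybenzyl]oxolan-2-one | O=C1C[C@H](Cc2cc(C=C)c(OCc3ccccc3)c(OC)c2)CO1 | intermediate
9 | (4S)-4-[4-(benzyloxy)-3-(1,2-dihydroxyethyl)-5-methoxybenzyl]oxolan-2-one, both carbinol epimers | O=C1C[C@H](Cc2cc(C(O)CO)c(OCc3ccccc3)c(OC)c2)CO1 | intermediate
10 | (4S)-4-{4-(benzyloxy)-3-[2-(TBS-oxy)-1-hydroxyethyl]-5-methoxybenzyl}oxolan-2-one | O=C1C[C@H](Cc2cc(C(O)CO[Si](C)(C)C(C)(C)C)c(OCc3ccccc3)c(OC)c2)CO1 | intermediate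
11 | (4S)-4-{4-hydroxy-3-[2-(TBS-oxy)-1-hydroxyethyl]-5-methoxybenzyl}oxolan-2-one | O=C1C[C@H](Cc2cc(OC)c(O)c(c2)C(O)CO[Si](C)(C)C(C)(C)C)CO1 | intermediate
12 | (4S)-4-{4-hydroxy-3-[2-(TBS-oxy)-1-(p-tolylsulfonyl)ethyl]-5-methoxybenzyl}oxolan-2-one, either sulfone epimer | O=C1C[C@H](Cc2cc(OC)c(O)c(c2)C(CO[Si](C)(C)C(C)(C)C)S(=O)(=O)c2ccc(C)cc2)CO1 | intermediate
13 | (2S,5S)-hexane-2,5-diol | C[C@H](O)CC[C@H](C)O | starting material
14 | (2S,5S)-hexane-2,5-diyl dimethanesulfonate | C[C@H](OS(C)(=O)=O)CC[C@H](C)OS(C)(=O)=O | intermediate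
15 | (2R,5R)-2,5-dimethylthiolane | C[C@@H]1CC[C@@H](C)S1 | intermediate
16 | vanillin | COc1cc(C=O)ccc1O | starting material
17 | 3-methoxy-4-(TIPS-oxy)benzaldehyde | COc1cc(C=O)ccc1O[Si](C(C)C)(C(C)C)C(C)C | intermediate
18 | [3-methoxy-4-(TIPS-oxy)phenyl]methanol | COc1cc(CO)ccc1O[Si](C(C)C)(C(C)C)C(C)C | intermediate
19 | 4-(bromomethyl)-2-methoxy-1-(TIPS-oxy)benzene | COc1cc(CBr)ccc1O[Si](C(C)C)(C(C)C)C(C)C | intermediate
20 | (2R,5R)-1-[3-methoxy-4-(TIPS-oxy)benzyl]-2,5-dimethylthiolan-1-ium triflate | C[C@@H]1CC[C@@H](C)[S+]1Cc1ccc(O[Si](C(C)C)(C(C)C)C(C)C)c(OC)c1.[O-]S(=O)(=O)C(F)(F)F | intermediate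
21 | 6-[(E)-2-(TBS-oxy)ethylidene]-2-methoxy-4-{[(3S)-5-oxooxolan-3-yl]methyl}cyclohexa-2,4-dien-1-one (o-quinone methide) | O=C1C[C@H](CC2=C/C(=C\CO[Si](C)(C)C(C)(C)C)C(=O)C(OC)=C2)CO1 | intermediate
22 | (2R,5R)-2,5-dimethylthiolanium [3-methoxy-4-(TIPS-oxy)phenyl]methylide | C[C@@H]1CC[C@@H](C)[S+]1[CH-]c1ccc(O[Si](C(C)C)(C(C)C)C(C)C)c(OC)c1 | intermediate
23 | phenoxide–thiolanium betaine, S at the sulfonium-bearing carbon and S at the future C3 | O=C1C[C@H](Cc2cc(OC)c([O-])c(c2)[C@@H](CO[Si](C)(C)C(C)(C)C)[C@@H](c2ccc(O[Si](C(C)C)(C(C)C)C(C)C)c(OC)c2)[S+]2[C@H](C)CC[C@H]2C)CO1 | intermediate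
24 | (4S)-4-({(2R,3S)-3-[(TBS-oxy)methyl]-7-methoxy-2-[3-methoxy-4-(TIPS-oxy)phenyl]-2,3-dihydro-1-benzofuran-5-yl}methyl)oxolan-2-one | O=C1C[C@H](Cc2cc(OC)c3c(c2)[C@@H](CO[Si](C)(C)C(C)(C)C)[C@H](c2ccc(O[Si](C(C)C)(C(C)C)C(C)C)c(OC)c2)O3)CO1 | intermediate
25 | methyl 3-bromo-4-hydroxy-5-methoxybenzoate | COC(=O)c1cc(Br)c(O)c(OC)c1 | starting material
26 | methyl 3-bromo-4-(TBS-oxy)-5-methoxybenzoate | COC(=O)c1cc(Br)c(O[Si](C)(C)C(C)(C)C)c(OC)c1 | intermediate
27 | methyl 3-(2-tert-butoxy-2-oxoethyl)-4-(TBS-oxy)-5-methoxybenzoate | COC(=O)c1cc(CC(=O)OC(C)(C)C)c(O[Si](C)(C)C(C)(C)C)c(OC)c1 | intermediate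
28 | [2-(TBS-oxy)-3-methoxy-5-(methoxycarbonyl)phenyl]acetic acid | COC(=O)c1cc(CC(=O)O)c(O[Si](C)(C)C(C)(C)C)c(OC)c1 | intermediate
29 | (4S)-4-benzyl-1,3-oxazolidin-2-one | O=C1N[C@@H](Cc2ccccc2)CO1 | starting material
30 | mixed anhydride of 28 with pivalic acid | COC(=O)c1cc(CC(=O)OC(=O)C(C)(C)C)c(O[Si](C)(C)C(C)(C)C)c(OC)c1 | intermediate
31 | methyl 3-{2-[(4S)-4-benzyl-2-oxo-1,3-oxazolidin-3-yl]-2-oxoethyl}-4-(TBS-oxy)-5-methoxybenzoate | COC(=O)c1cc(CC(=O)N2[C@@H](Cc3ccccc3)COC2=O)c(O[Si](C)(C)C(C)(C)C)c(OC)c1 | intermediate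
32 | O-trimethylsilyl ether of 33 | COc1cc([C@@H](O[Si](C)(C)C)[C@H](C(=O)N2[C@@H](Cc3ccccc3)COC2=O)c2cc(C(=O)OC)cc(OC)c2O[Si](C)(C)C(C)(C)C)ccc1O[Si](C(C)C)(C(C)C)C(C)C | intermediate
33 | (2R,3S)-anti-aldol imide | COc1cc([C@@H](O)[C@H](C(=O)N2[C@@H](Cc3ccccc3)COC2=O)c2cc(C(=O)OC)cc(OC)c2O[Si](C)(C)C(C)(C)C)ccc1O[Si](C(C)C)(C(C)C)C(C)C | intermediate
34 | methyl 4-(TBS-oxy)-3-{(1S,2S)-1,3-dihydroxy-1-[3-methoxy-4-(TIPS-oxy)phenyl]propan-2-yl}-5-methoxybenzoate | COc1cc([C@@H](O)[C@H](CO)c2cc(C(=O)OC)cc(OC)c2O[Si](C)(C)C(C)(C)C)ccc1O[Si](C(C)C)(C(C)C)C(C)C | intermediate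
35 | bis-TBS ether of 34 | COc1cc([C@@H](O[Si](C)(C)C(C)(C)C)[C@H](CO[Si](C)(C)C(C)(C)C)c2cc(C(=O)OC)cc(OC)c2O[Si](C)(C)C(C)(C)C)ccc1O[Si](C(C)C)(C(C)C)C(C)C | intermediate
36 | ring A benzylic alcohol | COc1cc([C@@H](O[Si](C)(C)C(C)(C)C)[C@H](CO[Si](C)(C)C(C)(C)C)c2cc(CO)cc(OC)c2O[Si](C)(C)C(C)(C)C)ccc1O[Si](C(C)C)(C(C)C)C(C)C | intermediate
37 | ring A benzylic bromide | COc1cc([C@@H](O[Si](C)(C)C(C)(C)C)[C@H](CO[Si](C)(C)C(C)(C)C)c2cc(CBr)cc(OC)c2O[Si](C)(C)C(C)(C)C)ccc1O[Si](C(C)C)(C(C)C)C(C)C | intermediate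
38 | lithium enolate of 24 | [Li+].[O-]C1=C[C@H](Cc2cc(OC)c3c(c2)[C@@H](CO[Si](C)(C)C(C)(C)C)[C@H](c2ccc(O[Si](C(C)C)(C(C)C)C(C)C)c(OC)c2)O3)CO1 | intermediate
39 | hexasilylated (3S,4S)-trans-dibenzylbutyrolactone (four TBS, two TIPS) | COc1cc([C@@H](O[Si](C)(C)C(C)(C)C)[C@H](CO[Si](C)(C)C(C)(C)C)c2cc(C[C@@H]3C(=O)OC[C@H]3Cc3cc(OC)c4c(c3)[C@@H](CO[Si](C)(C)C(C)(C)C)[C@H](c3ccc(O[Si](C(C)C)(C(C)C)C(C)C)c(OC)c3)O4)cc(OC)c2O[Si](C)(C)C(C)(C)C)ccc1O[Si](C(C)C)(C(C)C)C(C)C | intermediate
40 | (3S,4S)-3-{3-[(1S,2S)-1,3-dihydroxy-1-(4-hydroxy-3-methoxyphenyl)propan-2-yl]-4-hydroxy-5-methoxybenzyl}-4-{[(2R,3S)-2-(4-hydroxy-3-methoxyphenyl)-3-(hydroxymethyl)-7-methoxy-2,3-dihydro-1-benzofuran-5-yl]methyl}oxolan-2-one | COc1cc([C@@H](O)[C@H](CO)c2cc(C[C@@H]3C(=O)OC[C@H]3Cc3cc(OC)c4c(c3)[C@@H](CO)[C@H](c3ccc(O)c(OC)c3)O4)cc(OC)c2O)ccc1O | target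

## Step count

Total step count: 27.
Longest linear sequence: 12 steps (steps 1–9, 16, 26, 27, from 5-bromovanillin). The ring A branch runs 11 steps (17–25, 26, 27).

## Steps most likely to fail

**Step 16.**
- What may go wrong: the alkyl-substituted quinone methide may tautomerise by a 1,5-hydrogen shift. The phenoxide may be O-benzylated by the sulfonium salt. The deprotonated sulfone may lose silanolate by β-elimination. The thiolane may discriminate the ylide faces only weakly.
- Fallback (known chemistry): it sets out from bromolactone 7 and returns at 24, building the ring by aldol and etherification.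
- Negishi-type coupling of 7 with ClZnCH2CO2t-Bu (conditions of step 18) would give the tert-butyl arylacetate F1. TFA would give the arylacetic acid F2, and mixed-anhydride acylation of 29 would give the imide F3.
- The magnesium-catalysed anti-aldol of step 21 with aldehyde 17 would give the (2R,3S)-aldol imide F4. NaBH4 in THF/H2O would give the (1S,2S)-diol F5 with the lactone kept. TBSCl/imidazole would give the primary silyl ether F6, and hydrogenolysis (H2, Pd/C, EtOAc) would give the phenol F7.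
- Intramolecular Mitsunobu etherification (DIAD, PPh3, THF, 0 °C) would then close O1–C2 with inversion at the carbinol carbon to give 24. C3 would come from the auxiliary, and any ionisation of the electron-rich benzylic centre should still collapse to the trans ring.

**Step 21.**
- What may go wrong: anti selectivity may erode, the acidic α-aryl centre may epimerise or undergo retro-aldol cleavage under the amine, and the ortho silyloxy group may slow the addition.
- Fallback: it sets out from acid 28 and returns at 35. It sets C8' by auxiliary-controlled hydroxymethylation and C7' by Felkin–Anh addition of an aryl nucleophile to an aldehyde, so C7' becomes the former acyl carbon.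
- Acylation of (4R)-4-benzyl-1,3-oxazolidin-2-one with 28 (conditions of step 20) would give the antipodal imide F8. The titanium enolate (TiCl4, i-Pr2NEt, CH2Cl2, 0 °C) with 1,3,5-trioxane/TiCl4 would give the (2S)-hydroxymethyl imide F9, and TBSCl/imidazole would give the silyl ether F10.
- EtSLi (from EtSH and n-BuLi) would give the ethyl thioester F11. Fukuyama reduction (Et3SiH, Pd/C, acetone) would give the α-aryl aldehyde F12 under neutral conditions.
- Commercial 4-bromo-2-methoxyphenol with TIPSCl/imidazole would give the aryl bromide F13, and Mg in THF would give the aryl Grignard reagent F14. Its addition to F12 at −78 °C, anti to the ring A aryl group, should favour the (1S,2S)-alcohol F15. TBSOTf/2,6-lutidine would convert F15 into 35.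

**Step 9.**
- What may go wrong: ionisation may be sluggish because the β-silyloxy group withdraws electron density, and the sulfinic acid may remove or shift the primary silyl ether.
- Fallback: it sets out from 10 and returns at 12, forming the C–S bond by SN2 chemistry on the benzyl-protected series.
- Mitsunobu thioetherification of 10 with 4-methylbenzenethiol (DIAD, PPh3, THF) would give the aryl sulfide F16. mCPBA (CH2Cl2, 0 °C) would give the O-benzyl sulfone F17, and hydrogenolysis (H2, Pd/C, EtOAc) would release phenol 12.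

## Further compounds

F1 | step 16 | tert-butyl [2-(benzyloxy)-3-methoxy-5-{[(3S)-5-oxooxolan-3-yl]methyl}phenyl]acetate | O=C1C[C@H](Cc2cc(CC(=O)OC(C)(C)C)c(OCc3ccccc3)c(OC)c2)CO1
F2 | step 16 | [2-(benzyloxy)-3-methoxy-5-{[(3S)-5-oxooxolan-3-yl]methyl}phenyl]acetic acid | O=C1C[C@H](Cc2cc(CC(=O)O)c(OCc3ccccc3)c(OC)c2)CO1
F3 | step 16 | (4S)-4-benzyl-3-{[2-(benzyloxy)-3-methoxy-5-{[(3S)-5-oxooxolan-3-yl]methyl}phenyl]acetyl}-1,3-oxazolidin-2-one | O=C1C[C@H](Cc2cc(CC(=O)N3[C@@H](Cc4ccccc4)COC3=O)c(OCc3ccccc3)c(OC)c2)CO1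
F4 | step 16 | (2R,3S)-anti-aldol imide of the ring B series | COc1cc([C@@H](O)[C@H](C(=O)N2[C@@H](Cc3ccccc3)COC2=O)c2cc(C[C@H]3CC(=O)OC3)cc(OC)c2OCc2ccccc2)ccc1O[Si](C(C)C)(C(C)C)C(C)C
F5 | step 16 | (4S)-4-[4-(benzyloxy)-3-{(1S,2S)-1,3-dihydroxy-1-[3-methoxy-4-(TIPS-oxy)phenyl]propan-2-yl}-5-methoxybenzyl]oxolan-2-one | COc1cc([C@@H](O)[C@H](CO)c2cc(C[C@H]3CC(=O)OC3)cc(OC)c2OCc2ccccc2)ccc1O[Si](C(C)C)(C(C)C)C(C)C
F6 | step 16 | primary TBS ether of F5 | COc1cc([C@@H](O)[C@H](CO[Si](C)(C)C(C)(C)C)c2cc(C[C@H]3CC(=O)OC3)cc(OC)c2OCc2ccccc2)ccc1O[Si](C(C)C)(C(C)C)C(C)C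
F7 | step 16 | debenzylated phenol of F6 | COc1cc([C@@H](O)[C@H](CO[Si](C)(C)C(C)(C)C)c2cc(C[C@H]3CC(=O)OC3)cc(OC)c2O)ccc1O[Si](C(C)C)(C(C)C)C(C)C
F8 | step 21 | methyl 3-{2-[(4R)-4-benzyl-2-oxo-1,3-oxazolidin-3-yl]-2-oxoethyl}-4-(TBS-oxy)-5-methoxybenzoate | COC(=O)c1cc(CC(=O)N2[C@H](Cc3ccccc3)COC2=O)c(O[Si](C)(C)C(C)(C)C)c(OC)c1
F9 | step 21 | (2S)-3-hydroxy-2-arylpropanoyl imide of the (4R)-auxiliary | O=C([C@H](CO)c1cc(C(=O)OC)cc(OC)c1O[Si](C)(C)C(C)(C)C)N1[C@H](Cc2ccccc2)COC1=O
F10 | step 21 | TBS ether of F9 | O=C([C@H](CO[Si](C)(C)C(C)(C)C)c1cc(C(=O)OC)cc(OC)c1O[Si](C)(C)C(C)(C)C)N1[C@H](Cc2ccccc2)COC1=O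
F11 | step 21 | S-ethyl (2S)-3-(TBS-oxy)-2-arylpropanethioate | CCSC(=O)[C@H](CO[Si](C)(C)C(C)(C)C)c1cc(C(=O)OC)cc(OC)c1O[Si](C)(C)C(C)(C)C
F12 | step 21 | methyl 4-(TBS-oxy)-3-[(2S)-1-(TBS-oxy)-3-oxopropan-2-yl]-5-methoxybenzoate | O=C[C@H](CO[Si](C)(C)C(C)(C)C)c1cc(C(=O)OC)cc(OC)c1O[Si](C)(C)C(C)(C)C
F13 | step 21 | 4-bromo-2-methoxy-1-(TIPS-oxy)benzene | COc1cc(Br)ccc1O[Si](C(C)C)(C(C)C)C(C)C
F14 | step 21 | [3-methoxy-4-(TIPS-oxy)phenyl]magnesium bromide | COc1cc([Mg]Br)ccc1O[Si](C(C)C)(C(C)C)C(C)C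
F15 | step 21 | methyl 4-(TBS-oxy)-3-{(1S,2S)-3-(TBS-oxy)-1-hydroxy-1-[3-methoxy-4-(TIPS-oxy)phenyl]propan-2-yl}-5-methoxybenzoate | COc1cc([C@@H](O)[C@H](CO[Si](C)(C)C(C)(C)C)c2cc(C(=O)OC)cc(OC)c2O[Si](C)(C)C(C)(C)C)ccc1O[Si](C(C)C)(C(C)C)C(C)C
F16 | step 9 | (4S)-4-{4-(benzyloxy)-3-[2-(TBS-oxy)-1-(p-tolylsulfanyl)ethyl]-5-methoxybenzyl}oxolan-2-one | O=C1C[C@H](Cc2cc(C(CO[Si](C)(C)C(C)(C)C)Sc3ccc(C)cc3)c(OCc3ccccc3)c(OC)c2)CO1
F17 | step 9 | (4S)-4-{4-(benzyloxy)-3-[2-(TBS-oxy)-1-(p-tolylsulfonyl)ethyl]-5-methoxybenzyl}oxolan-2-one | O=C1C[C@H](Cc2cc(C(CO[Si](C)(C)C(C)(C)C)S(=O)(=O)c3ccc(C)cc3)c(OCc3ccccc3)c(OC)c2)CO1
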